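## Retrosynthetic overview

1. Feature read (side-chain locants: C1'' = CH2 on C8, C2'' = stereocentre, C3''/C4'' = CH2CH2, C5'' = distal alkene carbon). The two C(CH3)=CH2 units, on C2'' and at C5'', stand 1,5 to each other. C2'' is α to one of them and β to C8 of ring A. Both alkenes are therefore taken back to acetyl groups by a twofold methylenation.
2. The resulting 3-(arylmethyl)heptane-2,6-dione is cut at C8–C1''. It is the Michael adduct of a ring-A C–H of phloroacetophenone to 3-methyleneheptane-2,6-dione, the Rauhut–Currier dimer of methyl vinyl ketone. C2'' (R) is set in the same operation by catalyst-controlled protonation.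
3. C8 versus C6: on bis-MOM protection the OH flanked by the acetyl group and the side chain stays free, and it later becomes O1.
4. Ring order: A is bought. C is closed next as a flat chromone from the acetyl group plus one carbon. B is joined last at C2–C1' by a Rh-catalysed asymmetric 1,4-addition that sets C2 (S). MOM removal follows.

Key step: step 2

Assumption: the absolute sense of induction of the chiral amine (step 2) and the chiral diene (step 8) is not derived here; both enantiomers of each are accessible, and the one giving (R) at C2'' and (S) at C2 is meant.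

## Route

Step 1
Reactants: 1 methyl vinyl ketone (but-3-en-2-one), two molecules
Product: 2 3-methyleneheptane-2,6-dione
Conditions: DABCO (10 mol %), neat, rt; distillation
Reagents that add atoms: none
Why: Rauhut–Currier head-to-tail dimerisation, in which DABCO adds to one enone, the zwitterionic enolate adds through its α-carbon to a second enone, and loss of DABCO leaves the α-methylene 1,5-diketone without any stereocentre.

Step 2
Reactants: 2 3-methyleneheptane-2,6-dione; 3 2,4,6-trihydroxyacetophenone (1.5 equiv)
Product: 4 (3R)-3-[(3-acetyl-2,4,6-trihydroxyphenyl)methyl]heptane-2,6-dione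
Conditions: trans-N1,N1-diethylcyclohexane-1,2-diamine·TfOH (single enantiomer, 20 mol %), THF/CHCl3, 0 °C
Reagents that add atoms: none
Why: Proposed new method: the primary amine of the catalyst condenses with the conjugated C2 carbonyl of 2 to an α-substituted iminium ion, the acidic acylphloroglucinol 3, held as a hydrogen-bonded phenolate as 4-hydroxycoumarin is in amine-catalysed Michael additions to enones, attacks the unhindered exocyclic CH2 with its C3, and rearomatisation leaves a catalyst-bound enamine that is protonated and hydrolysed. The closest known reaction type is the chiral primary-amine-catalysed Friedel–Crafts conjugate addition with enantioselective enamine protonation of indoles and α-substituted vinyl ketones; what is new is the acylphloroglucinol as the arene partner. No ring is closed; the step forms the C8–C1'' bond and brings in eight of the ten side-chain carbons. The only new stereocentre, C2'' (R), is set in the C-protonation of the enamine, in which the protonated tertiary amine of the catalyst, a far stronger acid than the phenols in this medium, hands its proton to one enamine face from within the catalyst. The step needs C- over O-alkylation (the oxa-Michael adduct reverts, the C-adduct ends in an aromatic sink), mono- over bis-alkylation (C3 and C5 of 3 are equivalent and 3 is used in excess) and activation of the enone rather than of the isolated C6 ketone (only the conjugated iminium ion is a carbon electrophile). The α-branched ketone of 4 re-forms an enamine only slowly and sits partly as a cyclic hemiketal on the flanking OH, which should guard C2'' against racemisation.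

Step 3
Reactants: 4 (3R)-3-[(3-acetyl-2,4,6-trihydroxyphenyl)methyl]heptane-2,6-dione
Product: 5 (3R)-3-{[3-acetyl-2-hydroxy-4,6-bis(methoxymethoxy)phenyl]methyl}heptane-2,6-dione
Conditions: MOMCl (2.2 equiv), i-Pr2NEt (2.5 equiv), CH2Cl2, 0 °C
Reagents that add atoms: chloromethyl methyl ether (MOMCl), COCCl
Why: Selective phenol O-alkylation (MOM protection), in which the two less hindered OH groups react while the OH flanked by acetyl group and side chain stays in the hydrogen-bond chelate and is kept as the future O1, and the hindered amine is too weak to enolise the ketone at C2''.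

Step 4
Reactants: 5 (3R)-3-{[3-acetyl-2-hydroxy-4,6-bis(methoxymethoxy)phenyl]methyl}heptane-2,6-dione
Product: 6 1-{2-hydroxy-4,6-bis(methoxymethoxy)-3-[(2R)-5-methyl-2-(prop-1-en-2-yl)hex-5-en-1-yl]phenyl}ethan-1-one
Conditions: MePPh3Br (4.5 equiv), KOt-Bu (4.2 equiv), THF, 0 °C; then 5 added at −78 → 0 °C; aq NH4Cl
Reagents that add atoms: methyltriphenylphosphonium bromide, C[P+](c1ccccc1)(c1ccccc1)c1ccccc1.[Br-]
Why: Twofold Wittig methylenation of the two aliphatic methyl ketones, in which the di-ortho-substituted aryl ketone is inert as its phenoxide (a vinylogous carboxylate), and fast addition of excess ylide at low temperature should outrun deprotonation of the tertiary C2''–H, so that the stereocentre is carried through and is no longer acidic afterwards.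

Step 5
Reactants: 6 1-{2-hydroxy-4,6-bis(methoxymethoxy)-3-[(2R)-5-methyl-2-(prop-1-en-2-yl)hex-5-en-1-yl]phenyl}ethan-1-one
Product: 8 5,7-bis(methoxymethoxy)-8-[(2R)-5-methyl-2-(prop-1-en-2-yl)hex-5-en-1-yl]-4H-chromen-4-one, via enaminone 7 (not isolated)
Conditions: Me2NCH(OMe)2, toluene, 95 °C; evaporate; AcOH, toluene, 70 °C
Reagents that add atoms: N,N-dimethylformamide dimethyl acetal, COC(OC)N(C)C
Why: Standard enaminone route to chromones, in which the only remaining acidic CH3 condenses with the amide acetal and the only free phenol then closes ring C by addition–elimination (loss of Me2NH), placing the side chain at C8; weak acid spares the MOM ethers and the alkenes.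

Step 6
Reactants: 9 4-bromoresorcinol (4-bromobenzene-1,3-diol)
Product: 10 1-bromo-2,4-bis(methoxymethoxy)benzene
Conditions: MOMCl (2.4 equiv), i-Pr2NEt (3 equiv), CH2Cl2, 0 °C → rt
Reagents that add atoms: chloromethyl methyl ether (MOMCl), COCCl
Why: Plain MOM protection of both phenols, needed for the metalation that follows.

Step 7
Reactants: 10 1-bromo-2,4-bis(methoxymethoxy)benzene
Product: 13 2,4-bis(methoxymethoxy)phenylboronic acid, via aryllithium 11 (not isolated), via lithium triisopropyl arylborate 12 (not isolated)
Conditions: n-BuLi, THF, −78 °C; B(Oi-Pr)3, −78 °C → rt; aq NH4Cl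
Reagents that add atoms: triisopropyl borate, CC(C)OB(OC(C)C)OC(C)C; water, O
Why: Bromine–lithium exchange, borylation and mild hydrolysis, a standard arylboronic acid synthesis in which the ortho MOM ether stabilises the aryllithium by chelation.

Step 8
Reactants: 8 5,7-bis(methoxymethoxy)-8-[(2R)-5-methyl-2-(prop-1-en-2-yl)hex-5-en-1-yl]-4H-chromen-4-one; 13 2,4-bis(methoxymethoxy)phenylboronic acid (3 equiv)
Product: 14 (2S)-2-[2,4-bis(methoxymethoxy)phenyl]-5,7-bis(methoxymethoxy)-8-[(2R)-5-methyl-2-(prop-1-en-2-yl)hex-5-en-1-yl]-2,3-dihydro-4H-chromen-4-one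
Conditions: [RhCl(C2H4)2]2 (2.5 mol %), 2,5-diphenylbicyclo[2.2.2]octa-2,5-diene (single enantiomer, 5.5 mol %), aq KOH (10 mol %), toluene/H2O, 40 °C
Reagents that add atoms: none
Why: Rhodium-catalysed asymmetric 1,4-addition of an arylboronic acid to a chromone (Hayashi–Miyaura reaction), in which the chiral diene alone decides the face of C2 attacked by aryl–Rh and gives 2S irrespective of the remote C2'', while the isolated 1,1-disubstituted alkenes do not insert.

Step 9
Reactants: 14 (2S)-2-[2,4-bis(methoxymethoxy)phenyl]-5,7-bis(methoxymethoxy)-8-[(2R)-5-methyl-2-(prop-1-en-2-yl)hex-5-en-1-yl]-2,3-dihydro-4H-chromen-4-one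
Product: 15 remangiflavanone B, (2S)-2-(2,4-dihydroxyphenyl)-5,7-dihydroxy-8-[(2R)-5-methyl-2-(prop-1-en-2-yl)hex-5-en-1-yl]-2,3-dihydro-4H-chromen-4-one
Conditions: HCl (0.5 M in MeOH), rt → 40 °C
Reagents that add atoms: none
Why: Acid-catalysed transacetalisation to methanol frees the four phenols, and phenolic MOM ethers should cleave faster than the alkenes are protonated (as in the deprotection of prenylated flavonoids), while acid, unlike base, does not open ring C, so C2 and C2'' are kept.

## Compound list

1 | methyl vinyl ketone | C=CC(C)=O | starting material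
2 | 3-methyleneheptane-2,6-dione | C=C(CCC(C)=O)C(C)=O | intermediate
3 | 2,4,6-trihydroxyacetophenone | CC(=O)c1c(O)cc(O)cc1O | starting material
4 | (3R)-3-[(3-acetyl-2,4,6-trihydroxyphenyl)methyl]heptane-2,6-dione | CC(=O)CC[C@H](Cc1c(O)cc(O)c(C(C)=O)c1O)C(C)=O | intermediate
5 | (3R)-3-{[3-acetyl-2-hydroxy-4,6-bis(methoxymethoxy)phenyl]methyl}heptane-2,6-dione | CC(=O)CC[C@H](Cc1c(OCOC)cc(OCOC)c(C(C)=O)c1O)C(C)=O | intermediate
6 | 1-{2-hydroxy-4,6-bis(methoxymethoxy)-3-[(2R)-5-methyl-2-(prop-1-en-2-yl)hex-5-en-1-yl]phenyl}ethan-1-one | C=C(C)CC[C@H](Cc1c(OCOC)cc(OCOC)c(C(C)=O)c1O)C(=C)C | intermediate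
7 | (E)-3-(dimethylamino)-1-aryl-prop-2-en-1-one derived from 6 (enaminone) | C=C(C)CC[C@H](Cc1c(OCOC)cc(OCOC)c(C(=O)/C=C/N(C)C)c1O)C(=C)C | intermediate (not isolated)
8 | 5,7-bis(methoxymethoxy)-8-[(2R)-5-methyl-2-(prop-1-en-2-yl)hex-5-en-1-yl]-4H-chromen-4-one | C=C(C)CC[C@H](Cc1c(OCOC)cc(OCOC)c2c1OC=CC2=O)C(=C)C | intermediate
9 | 4-bromoresorcinol | Oc1ccc(Br)c(O)c1 | starting material
10 | 1-bromo-2,4-bis(methoxymethoxy)benzene | COCOc1ccc(Br)c(OCOC)c1 | intermediate
11 | 2,4-bis(methoxymethoxy)phenyllithium | [Li]c1ccc(OCOC)cc1OCOC | intermediate (not isolated)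
12 | lithium triisopropyl [2,4-bis(methoxymethoxy)phenyl]borate | [Li+].CC(C)O[B-](OC(C)C)(OC(C)C)c1ccc(OCOC)cc1OCOC | intermediate (not isolated)
13 | 2,4-bis(methoxymethoxy)phenylboronic acid | OB(O)c1ccc(OCOC)cc1OCOC | intermediate
14 | (2S,2''R)-tetra-O-MOM-remangiflavanone B | C=C(C)CC[C@H](Cc1c(OCOC)cc(OCOC)c2c1O[C@H](c1ccc(OCOC)cc1OCOC)CC2=O)C(=C)C | intermediate
15 | remangiflavanone B | C=C(C)CC[C@H](Cc1c(O)cc(O)c2c1O[C@H](c1ccc(O)cc1O)CC2=O)C(=C)C | target

## Step count and risks

Total step count: 9. Longest linear sequence: 7 (steps 1, 2, 3, 4, 5, 8, 9).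

**1. Step 2 (key step, new method).**

What may go wrong:
- The arene may attack the iminium ion too slowly.
- Proton transfer from the flanking phenols or the medium may bypass the catalyst and erode facial selectivity at C2''.
- A second alkylation may occur at C5.
- Enamine formation at the isolated ketone may lead to Robinson-type aldol closure of the 1,5-diketone.
- C2'' may slowly racemise through re-formed enamine.

The fallback sets out from 3 and returns at 6. It uses known chemistry and moves the stereo-defining bond to C2''–C3'', the bond that the biosynthesis makes by prenylating a prenyl group. C-Prenylation of 3 (prenyl bromide, DBU, THF) gives 3-prenylphloroacetophenone F1. Selective MOM protection (MOMCl, i-Pr2NEt) gives the 4,6-bis-MOM ether F2. (E)-Selective allylic oxidation (cat. SeO2, t-BuOOH, CH2Cl2) gives the (E)-allylic alcohol F3. An Appel reaction (PPh3, CCl4) then gives the (E)-allylic chloride F4. The last operation is a copper-catalysed enantioselective SN2' allylic alkylation (CuTC, chiral phosphoramidite, CH2Cl2, −78 °C). It uses slowly added 3-methylbut-3-enylmagnesium bromide F5, made from 4-bromo-2-methylbut-1-ene and Mg. The first equivalent of F5 turns the chelated phenol into a magnesium phenoxide that also shields the flanked aryl ketone. This reaction forms C2''–C3'', sets C2'' and transposes the alkene to the isopropenyl group, giving 6 directly.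

**2. Step 4.**

What may go wrong:
- The basic ylide may enolise the ketones, leading to epimerisation at C2'' or intramolecular aldol closure.
- The hindered α-branched ketone may convert incompletely.
- The aryl ketone may be partly attacked.

The fallback sets out from 5 and returns at 6. It separates C–C bond formation from elimination. Non-basic addition of Me3SiCH2Li/CeCl3 (THF, −78 °C) to both aliphatic ketones gives the bis(β-hydroxysilane) F6 as a mixture of carbinol epimers. F6 has no acidic C2''–H. Peterson elimination (KH, THF) then gives 6.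

**3. Step 8.**

What may go wrong:
- The electron-rich, ortho-alkoxy boronic acid may protodeboronate faster than it transmetalates.
- The hindered aryl–Rh species may insert slowly.
- Over-addition to the product carbonyl may occur.
- Base may open ring C, with loss of configuration at C2.

The fallback sets out from 6 and returns at 14. It closes O1–C2 instead of forming C2–C1'. 2,4-Dihydroxybenzaldehyde is protected (MOMCl, i-Pr2NEt) to 2,4-bis(methoxymethoxy)benzaldehyde F7. Claisen–Schmidt condensation with 6 (KOH, EtOH) gives the 2'-hydroxychalcone F8. Oxa-Michael closure (NaOAc, EtOH, reflux) gives the flavanone as its C2-epimer mixture F9. Kinetic resolution by Ru–TsDPEN transfer hydrogenation (HCO2H/Et3N) reduces the 2R epimer to the cis-(2R,4R)-flavan-4-ol F10 and leaves 14. F10 can be re-oxidised and re-equilibrated through F8.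

## Further compounds

F1 | step 2 | 1-[2,4,6-trihydroxy-3-(3-methylbut-2-en-1-yl)phenyl]ethan-1-one | CC(C)=CCc1c(O)cc(O)c(C(C)=O)c1O
F2 | step 2 | 1-[2-hydroxy-4,6-bis(methoxymethoxy)-3-(3-methylbut-2-en-1-yl)phenyl]ethan-1-one | CC(C)=CCc1c(OCOC)cc(OCOC)c(C(C)=O)c1O
F3 | step 2 | 1-{2-hydroxy-3-[(2E)-4-hydroxy-3-methylbut-2-en-1-yl]-4,6-bis(methoxymethoxy)phenyl}ethan-1-one | OC/C(C)=C/Cc1c(OCOC)cc(OCOC)c(C(C)=O)c1O
F4 | step 2 | 1-{3-[(2E)-4-chloro-3-methylbut-2-en-1-yl]-2-hydroxy-4,6-bis(methoxymethoxy)phenyl}ethan-1-one | ClC/C(C)=C/Cc1c(OCOC)cc(OCOC)c(C(C)=O)c1O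
F5 | step 2 | 3-methylbut-3-enylmagnesium bromide | C=C(C)CC[Mg]Br
F6 | step 4 | bis(β-hydroxysilane) from twofold Me3SiCH2 addition to 5 (carbinol epimers) | C[Si](C)(C)CC(C)(O)CC[C@H](Cc1c(OCOC)cc(OCOC)c(C(C)=O)c1O)C(C)(O)C[Si](C)(C)C
F7 | step 8 | 2,4-bis(methoxymethoxy)benzaldehyde | O=Cc1ccc(OCOC)cc1OCOC
F8 | step 8 | (E)-2'-hydroxychalcone from 6 and F7 | C=C(C)CC[C@H](Cc1c(OCOC)cc(OCOC)c(C(=O)/C=C/c2ccc(OCOC)cc2OCOC)c1O)C(=C)C
F9 | step 8 | (2RS,2''R)-tetra-O-MOM flavanone (C2-epimer mixture of 14) | C=C(C)CC[C@H](Cc1c(OCOC)cc(OCOC)c2c1OC(c1ccc(OCOC)cc1OCOC)CC2=O)C(=C)C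
F10 | step 8 | cis-(2R,4R,2''R)-tetra-O-MOM flavan-4-ol | C=C(C)CC[C@H](Cc1c(OCOC)cc(OCOC)c2c1O[C@@H](c1ccc(OCOC)cc1OCOC)C[C@H]2O)C(=C)C
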